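## Retrosynthetic overview

1. Target 24 ⇐ fluoride removal of eight silyl ethers from 23. The all-cis C6' centre of 23 ⇐ kinetic protonation of the enolate of the all-trans (exo) adduct 21, since C6' is the only epimerisable ring centre.
2. Cyclohexene ring (formed last) ⇐ chiral-borate-catalysed exo Diels–Alder reaction of chromandione diene 17 with 2'-hydroxychalcone 19 (sets C1' and C5' cis).
3. Quaternary C3 ⇐ Pd-catalysed asymmetric prenylation of 4-hydroxycoumarin 15; diene arm ⇐ Suzuki coupling on aryl bromide 10.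
4. Pyranone (lactone) ring (formed first) ⇐ carbonyldiimidazole closure of o-hydroxy deoxybenzoin 13 ⇐ Mg-templated ortho-acylation of phenol 4 with acid chloride 8.
5. Phenol 4 ⇐ Ir C–H borylation/oxidation of bis-silylated 2-bromoresorcinol. This puts the lactone oxygen para to bromine, so the side ring must end up at C6, not C8.

Assumption: the target is taken as the open keto form drawn (the ring substituents at C1', C5', C6' are all cis), and the sense of induction written for the chiral ligand of step 8 is assumed; the antipodal ligand is used if it proves opposite.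

Abbreviations: TBSO = tert-butyldimethylsilyloxy; TIPSO = triisopropylsilyloxy; primed locants = cyclohexene ring (C1' on the chromane, C2'=C3'(CH3), C4'H2, C5' aryl, C6' aroyl).

## Route

Step 1
Reactants: 1 2-bromoresorcinol (2-bromobenzene-1,3-diol)
Product: 2 2-bromo-1,3-bis(TBSO)benzene
Conditions: TBSCl (2.3 equiv), imidazole, DMF, rt
Reagents that add atoms: tert-butyldimethylsilyl chloride CC(C)(C)[Si](C)(C)Cl
Why: Imidazole-promoted silyl ether formation masks the future 5- and 7-hydroxyls with fluoride-labile groups that survive all later steps; no stereocentre is involved.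

Step 2
Reactants: 2 2-bromo-1,3-bis(TBSO)benzene
Product: 4 4-bromo-3,5-bis(TBSO)phenol, via aryl pinacol boronate 3 (not isolated)
Conditions: B2pin2 (1.0 equiv), [Ir(OMe)(cod)]2 (1.5 mol %), dtbpy (3 mol %), THF, 80 °C; then KHSO5 (Oxone), acetone/H2O, 0 °C → rt
Reagents that add atoms: bis(pinacolato)diboron CC1(C)OB(OC1(C)C)B1OC(C)(C)C(C)(C)O1 (boron held only in 3); potassium peroxymonosulfate [K+].[O-]S(=O)(=O)OO (phenol oxygen)
Why: Sterically governed iridium-catalysed C–H borylation takes the only C–H not flanked by a substituent (para to Br), and oxidation of the boronate gives the phenol, so the future lactone oxygen sits para to the bromine handle and the two remaining ring positions are equivalent.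

Step 3
Reactants: 5 2,4-dihydroxyphenylacetic acid
Product: 7 2-[2,4-bis(TBSO)phenyl]acetic acid, via silyl ester 6 (not isolated)
Conditions: TBSCl (3.3 equiv), imidazole, DMF, rt; then AcOH/THF/H2O, rt
Reagents that add atoms: tert-butyldimethylsilyl chloride CC(C)(C)[Si](C)(C)Cl
Why: Exhaustive silylation followed by selective hydrolysis of the labile silyl ester (aryl silyl ethers survive dilute acetic acid) gives the protected arylacetic acid.

Step 4
Reactants: 4 4-bromo-3,5-bis(TBSO)phenol; 7 2-[2,4-bis(TBSO)phenyl]acetic acid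
Product: 10 1-[3-bromo-6-hydroxy-2,4-bis(TBSO)phenyl]-2-[2,4-bis(TBSO)phenyl]ethan-1-one, via acid chloride 8 (not isolated), via bromomagnesium phenoxide 9 (not isolated)
Conditions: 7, (COCl)2, DMF (cat.), CH2Cl2, 0 °C, evaporate cold and use at once; 4, EtMgBr (1.0 equiv), Et2O/toluene, 0 °C; then 8 in toluene, 0 °C → rt; aq NH4Cl
Reagents that add atoms: oxalyl chloride ClC(=O)C(=O)Cl (chlorine held only in 8); ethylmagnesium bromide CC[Mg]Br (magnesium and bromine held only in 9)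
Why: Magnesium-templated ortho C-acylation of a phenoxide (Friedel–Crafts acylation through a six-membered chelate, Sartori–Casiraghi type) on a phloroglucinol-type ring whose two ortho positions are equivalent and whose para position is blocked gives a single deoxybenzoin without protic or strong Lewis acid that would strip the silyl ethers.

Step 5
Reactants: 11 2-methylbut-1-en-3-yne
Product: 12 4,4,5,5-tetramethyl-2-[(1E)-3-methylbuta-1,3-dien-1-yl]-1,3,2-dioxaborolane
Conditions: pinacolborane, Cp2Zr(H)Cl (5 mol %), Et3N (10 mol %), neat, 60 °C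
Reagents that add atoms: pinacolborane CC1(C)OBOC1(C)C
Why: Zirconocene-catalysed syn-hydroboration of the terminal alkyne (the 1,1-disubstituted alkene is untouched) gives the E-dienylboronate.

Step 6
Reactants: 10 bromo deoxybenzoin; 12 E-dienylboronate
Product: 13 1-[6-hydroxy-3-[(1E)-3-methylbuta-1,3-dien-1-yl]-2,4-bis(TBSO)phenyl]-2-[2,4-bis(TBSO)phenyl]ethan-1-one
Conditions: Pd(OAc)2 (5 mol %), SPhos (10 mol %), K3PO4, toluene/H2O (10:1), 70 °C
Reagents that add atoms: none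
Why: Suzuki–Miyaura coupling with SPhos, a ligand suited to di-ortho-substituted electron-rich aryl bromides, installs the dehydroprenyl diene with retention of the E geometry at the carbon that becomes C6.

Step 7
Reactants: 13 dienyl deoxybenzoin
Product: 15 3-[2,4-bis(TBSO)phenyl]-5,7-bis(TBSO)-4-hydroxy-6-[(1E)-3-methylbuta-1,3-dien-1-yl]-2H-chromen-2-one, via aryl imidazole-1-carboxylate 14 (not isolated)
Conditions: 1,1'-carbonyldiimidazole (2 equiv), THF, 45 °C; then DBU (1.5 equiv), 0 °C → rt; AcOH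
Reagents that add atoms: 1,1'-carbonyldiimidazole O=C(n1ccnc1)n1ccnc1
Why: The only free phenol is acylated first and the benzylic ketone enolate then closes onto the acyl imidazole (Claisen-type C-acylation, carbonylative lactonisation), so the lactone oxygen is fixed para to the diene; forming the enolate only after O-acylation avoids O-to-O silyl migration.

Step 8
Reactants: 15 4-hydroxycoumarin diene; 16 prenyl acetate (3-methylbut-2-en-1-yl acetate)
Product: 17 (3S)-3-[2,4-bis(TBSO)phenyl]-5,7-bis(TBSO)-6-[(1E)-3-methylbuta-1,3-dien-1-yl]-3-(3-methylbut-2-en-1-yl)chromane-2,4-dione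
Conditions: Pd2(dba)3·CHCl3 (2.5 mol %), (R,R)-DACH-phenyl Trost ligand (7.5 mol %), Et3N (1.2 equiv), CH2Cl2, 0 °C → rt
Reagents that add atoms: none
Why: Tsuji–Trost asymmetric allylic alkylation, in which the soft coumarin enolate attacks the less hindered terminus of the π-prenyl palladium complex inside the chiral pocket of the ligand, sets the quaternary (3S) centre, and any O-prenyl enol ether re-ionises and funnels to the C-alkylated dione.

Step 9
Reactants: 18 2,2',4,4'-tetrahydroxychalcone [(E)-1,3-bis(2,4-dihydroxyphenyl)prop-2-en-1-one]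
Product: 19 (E)-3-[2,4-bis(TBSO)phenyl]-1-[4-(TBSO)-2-hydroxyphenyl]prop-2-en-1-one
Conditions: TBSCl (3.2 equiv), imidazole, DMF, 0 °C → rt
Reagents that add atoms: tert-butyldimethylsilyl chloride CC(C)(C)[Si](C)(C)Cl
Why: Silyl ether formation at the three unchelated phenols leaves the carbonyl-hydrogen-bonded 2'-OH, the least nucleophilic one, free for boron binding in the cycloaddition.

Step 10
Reactants: 17 (3S)-chromandione diene; 19 2'-hydroxychalcone
Product: 20 (3S)-3-[2,4-bis(TBSO)phenyl]-6-[(1S,5R,6S)-5-[2,4-bis(TBSO)phenyl]-6-[4-(TBSO)-2-hydroxybenzoyl]-3-methylcyclohex-2-en-1-yl]-5,7-bis(TBSO)-3-(3-methylbut-2-en-1-yl)chromane-2,4-dione (exo adduct, ring substituents all trans)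
Conditions: B(OPh)3 (30 mol %), VANOL [3,3'-diphenyl-2,2'-binaphthalene-1,1'-diol] (30 mol %, using the enantiomer that gives 20), 4 Å MS, PhCF3, 40 °C; endo isomer removed by chromatography and discarded
Reagents that add atoms: none
Why: Chiral borate-templated Diels–Alder reaction of the 2'-hydroxychalcone (boron held by phenol and carbonyl, the ligand shielding one enone face) proceeds with the normal regiochemistry (CH2 terminus to the β-carbon), and the exo transition state gives the all-trans adduct, fixing C1' (S) and C5' (R) under catalyst control while C6' is corrected in step 12.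

Step 11
Reactants: 20 exo adduct with free 2-hydroxybenzoyl
Product: 21 (3S)-3-[2,4-bis(TBSO)phenyl]-6-[(1S,5R,6S)-5-[2,4-bis(TBSO)phenyl]-6-[4-(TBSO)-2-(TIPSO)benzoyl]-3-methylcyclohex-2-en-1-yl]-5,7-bis(TBSO)-3-(3-methylbut-2-en-1-yl)chromane-2,4-dione
Conditions: TIPSOTf, 2,6-lutidine, DMAP (cat.), CH2Cl2, 0 °C → rt
Reagents that add atoms: triisopropylsilyl triflate CC(C)[Si](OS(=O)(=O)C(F)(F)F)(C(C)C)C(C)C
Why: Triflate-driven silylation of the chelated phenol removes the acidic OH before enolisation, and the bulky triisopropylsilyl group is chosen because it does not migrate from the aryl oxygen to the neighbouring enolate oxygen.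

Step 12
Reactants: 21 all-trans ketone
Product: 23 (3S)-3-[2,4-bis(TBSO)phenyl]-6-[(1S,5R,6R)-5-[2,4-bis(TBSO)phenyl]-6-[4-(TBSO)-2-(TIPSO)benzoyl]-3-methylcyclohex-2-en-1-yl]-5,7-bis(TBSO)-3-(3-methylbut-2-en-1-yl)chromane-2,4-dione (ring substituents all cis), via potassium enolate 22 (not isolated)
Conditions: KN(SiMe3)2 (1.3 equiv), THF, −78 → −40 °C; then cannulated into AcOH/THF, −78 °C
Reagents that add atoms: potassium bis(trimethylsilyl)amide [K+].C[Si](C)(C)[N-][Si](C)(C)C (potassium held only in 22)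
Why: Zimmerman-type kinetic protonation of the exocyclic enolate, whose two cis-disposed flanking aryl groups are pushed pseudoaxial onto one face by allylic strain, delivers the proton to C6' from the opposite face and gives the contra-thermodynamic all-cis (6'R) ketone irreversibly at −78 °C, while C1', C5' and the non-enolisable C3 are untouched.

Step 13
Reactants: 23 all-cis silyl-protected ketone
Product: 24 (3S)-6-[(1S,5R,6R)-6-(2,4-dihydroxybenzoyl)-5-(2,4-dihydroxyphenyl)-3-methylcyclohex-2-en-1-yl]-3-(2,4-dihydroxyphenyl)-5,7-dihydroxy-3-(3-methylbut-2-en-1-yl)chromane-2,4-dione (target)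
Conditions: HF·pyridine (excess), pyridine/THF, 0 °C → rt
Reagents that add atoms: none
Why: Fluoride-driven cleavage of all eight aryl silyl ethers (Si–F bond formation) under buffered, non-basic, non-nucleophilic conditions neither opens the β-keto lactone nor epimerises C6' nor touches the two alkenes.

## Compound list

1 | 2-bromoresorcinol (2-bromobenzene-1,3-diol) | Oc1cccc(O)c1Br | starting material
2 | 2-bromo-1,3-bis(TBSO)benzene | CC(C)(C)[Si](C)(C)Oc1cccc(O[Si](C)(C)C(C)(C)C)c1Br | intermediate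
3 | 2-[4-bromo-3,5-bis(TBSO)phenyl]-4,4,5,5-tetramethyl-1,3,2-dioxaborolane | CC(C)(C)[Si](C)(C)Oc1cc(B2OC(C)(C)C(C)(C)O2)cc(O[Si](C)(C)C(C)(C)C)c1Br | intermediate (not isolated)
4 | 4-bromo-3,5-bis(TBSO)phenol | CC(C)(C)[Si](C)(C)Oc1cc(O)cc(O[Si](C)(C)C(C)(C)C)c1Br | intermediate
5 | 2,4-dihydroxyphenylacetic acid | OC(=O)Cc1ccc(O)cc1O | starting material
6 | tert-butyldimethylsilyl 2-[2,4-bis(TBSO)phenyl]acetate | CC(C)(C)[Si](C)(C)OC(=O)Cc1ccc(O[Si](C)(C)C(C)(C)C)cc1O[Si](C)(C)C(C)(C)C | intermediate (not isolated)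
7 | 2-[2,4-bis(TBSO)phenyl]acetic acid | OC(=O)Cc1ccc(O[Si](C)(C)C(C)(C)C)cc1O[Si](C)(C)C(C)(C)C | intermediate
8 | 2-[2,4-bis(TBSO)phenyl]acetyl chloride | ClC(=O)Cc1ccc(O[Si](C)(C)C(C)(C)C)cc1O[Si](C)(C)C(C)(C)C | intermediate (not isolated)
9 | bromomagnesium 4-bromo-3,5-bis(TBSO)phenoxide | CC(C)(C)[Si](C)(C)Oc1cc(O[Mg]Br)cc(O[Si](C)(C)C(C)(C)C)c1Br | intermediate (not isolated)
10 | 1-[3-bromo-6-hydroxy-2,4-bis(TBSO)phenyl]-2-[2,4-bis(TBSO)phenyl]ethan-1-one | O=C(Cc1ccc(O[Si](C)(C)C(C)(C)C)cc1O[Si](C)(C)C(C)(C)C)c1c(O)cc(O[Si](C)(C)C(C)(C)C)c(Br)c1O[Si](C)(C)C(C)(C)C | intermediate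
11 | 2-methylbut-1-en-3-yne | C=C(C)C#C | starting material
12 | 4,4,5,5-tetramethyl-2-[(1E)-3-methylbuta-1,3-dien-1-yl]-1,3,2-dioxaborolane | C=C(C)/C=C/B1OC(C)(C)C(C)(C)O1 | intermediate
13 | 1-[6-hydroxy-3-[(1E)-3-methylbuta-1,3-dien-1-yl]-2,4-bis(TBSO)phenyl]-2-[2,4-bis(TBSO)phenyl]ethan-1-one | O=C(Cc1ccc(O[Si](C)(C)C(C)(C)C)cc1O[Si](C)(C)C(C)(C)C)c1c(O)cc(O[Si](C)(C)C(C)(C)C)c(/C=C/C(C)=C)c1O[Si](C)(C)C(C)(C)C | intermediate
14 | 2-{[2,4-bis(TBSO)phenyl]acetyl}-4-[(1E)-3-methylbuta-1,3-dien-1-yl]-3,5-bis(TBSO)phenyl 1H-imidazole-1-carboxylate | O=C(Cc1ccc(O[Si](C)(C)C(C)(C)C)cc1O[Si](C)(C)C(C)(C)C)c1c(OC(=O)n2ccnc2)cc(O[Si](C)(C)C(C)(C)C)c(/C=C/C(C)=C)c1O[Si](C)(C)C(C)(C)C | intermediate (not isolated)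
15 | 3-[2,4-bis(TBSO)phenyl]-5,7-bis(TBSO)-4-hydroxy-6-[(1E)-3-methylbuta-1,3-dien-1-yl]-2H-chromen-2-one | O=C1Oc2cc(O[Si](C)(C)C(C)(C)C)c(/C=C/C(C)=C)c(O[Si](C)(C)C(C)(C)C)c2C(O)=C1c1ccc(O[Si](C)(C)C(C)(C)C)cc1O[Si](C)(C)C(C)(C)C | intermediate
16 | prenyl acetate (3-methylbut-2-en-1-yl acetate) | CC(C)=CCOC(C)=O | starting material
17 | (3S)-3-[2,4-bis(TBSO)phenyl]-5,7-bis(TBSO)-6-[(1E)-3-methylbuta-1,3-dien-1-yl]-3-(3-methylbut-2-en-1-yl)chromane-2,4-dione | CC(C)=CC[C@@]1(c2ccc(O[Si](C)(C)C(C)(C)C)cc2O[Si](C)(C)C(C)(C)C)C(=O)Oc2cc(O[Si](C)(C)C(C)(C)C)c(/C=C/C(C)=C)c(O[Si](C)(C)C(C)(C)C)c2C1=O | intermediate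
18 | 2,2',4,4'-tetrahydroxychalcone [(E)-1,3-bis(2,4-dihydroxyphenyl)prop-2-en-1-one] | O=C(/C=C/c1ccc(O)cc1O)c1ccc(O)cc1O | starting material
19 | (E)-3-[2,4-bis(TBSO)phenyl]-1-[4-(TBSO)-2-hydroxyphenyl]prop-2-en-1-one | O=C(/C=C/c1ccc(O[Si](C)(C)C(C)(C)C)cc1O[Si](C)(C)C(C)(C)C)c1ccc(O[Si](C)(C)C(C)(C)C)cc1O | intermediate
20 | (3S)-3-[2,4-bis(TBSO)phenyl]-6-[(1S,5R,6S)-5-[2,4-bis(TBSO)phenyl]-6-[4-(TBSO)-2-hydroxybenzoyl]-3-methylcyclohex-2-en-1-yl]-5,7-bis(TBSO)-3-(3-methylbut-2-en-1-yl)chromane-2,4-dione (all trans) | CC(C)=CC[C@@]1(c2ccc(O[Si](C)(C)C(C)(C)C)cc2O[Si](C)(C)C(C)(C)C)C(=O)Oc2cc(O[Si](C)(C)C(C)(C)C)c([C@H]3C=C(C)C[C@@H](c4ccc(O[Si](C)(C)C(C)(C)C)cc4O[Si](C)(C)C(C)(C)C)[C@@H]3C(=O)c3ccc(O[Si](C)(C)C(C)(C)C)cc3O)c(O[Si](C)(C)C(C)(C)C)c2C1=O | intermediate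
21 | (3S)-3-[2,4-bis(TBSO)phenyl]-6-[(1S,5R,6S)-5-[2,4-bis(TBSO)phenyl]-6-[4-(TBSO)-2-(TIPSO)benzoyl]-3-methylcyclohex-2-en-1-yl]-5,7-bis(TBSO)-3-(3-methylbut-2-en-1-yl)chromane-2,4-dione (all trans) | CC(C)=CC[C@@]1(c2ccc(O[Si](C)(C)C(C)(C)C)cc2O[Si](C)(C)C(C)(C)C)C(=O)Oc2cc(O[Si](C)(C)C(C)(C)C)c([C@H]3C=C(C)C[C@@H](c4ccc(O[Si](C)(C)C(C)(C)C)cc4O[Si](C)(C)C(C)(C)C)[C@@H]3C(=O)c3ccc(O[Si](C)(C)C(C)(C)C)cc3O[Si](C(C)C)(C(C)C)C(C)C)c(O[Si](C)(C)C(C)(C)C)c2C1=O | intermediate
22 | potassium enolate of 21 (C6' planar, exocyclic C=C(O–)aryl of undefined geometry; C3, C1' and C5' as in 21) | CC(C)=CC[C@@]1(c2ccc(O[Si](C)(C)C(C)(C)C)cc2O[Si](C)(C)C(C)(C)C)C(=O)Oc2cc(O[Si](C)(C)C(C)(C)C)c([C@H]3C=C(C)C[C@@H](c4ccc(O[Si](C)(C)C(C)(C)C)cc4O[Si](C)(C)C(C)(C)C)C3=C([O-])c3ccc(O[Si](C)(C)C(C)(C)C)cc3O[Si](C(C)C)(C(C)C)C(C)C)c(O[Si](C)(C)C(C)(C)C)c2C1=O.[K+] | intermediate (not isolated)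
23 | (3S)-3-[2,4-bis(TBSO)phenyl]-6-[(1S,5R,6R)-5-[2,4-bis(TBSO)phenyl]-6-[4-(TBSO)-2-(TIPSO)benzoyl]-3-methylcyclohex-2-en-1-yl]-5,7-bis(TBSO)-3-(3-methylbut-2-en-1-yl)chromane-2,4-dione (all cis) | CC(C)=CC[C@@]1(c2ccc(O[Si](C)(C)C(C)(C)C)cc2O[Si](C)(C)C(C)(C)C)C(=O)Oc2cc(O[Si](C)(C)C(C)(C)C)c([C@H]3C=C(C)C[C@@H](c4ccc(O[Si](C)(C)C(C)(C)C)cc4O[Si](C)(C)C(C)(C)C)[C@H]3C(=O)c3ccc(O[Si](C)(C)C(C)(C)C)cc3O[Si](C(C)C)(C(C)C)C(C)C)c(O[Si](C)(C)C(C)(C)C)c2C1=O | intermediate
24 | (3S)-6-[(1S,5R,6R)-6-(2,4-dihydroxybenzoyl)-5-(2,4-dihydroxyphenyl)-3-methylcyclohex-2-en-1-yl]-3-(2,4-dihydroxyphenyl)-5,7-dihydroxy-3-(3-methylbut-2-en-1-yl)chromane-2,4-dione | CC(C)=CC[C@@]1(c2ccc(O)cc2O)C(=O)Oc2cc(O)c([C@H]3C=C(C)C[C@@H](c4ccc(O)cc4O)[C@H]3C(=O)c3ccc(O)cc3O)c(O)c2C1=O | target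

## Step count, longest linear sequence and main risks

Total step count: 13. Longest linear sequence: 10 steps (steps 1, 2, 4, 6, 7, 8, 10, 11, 12, 13); steps 3, 5 and 9 are side branches.

**Risk at step 8 (asymmetric prenylation).** The quaternary centre is flanked by a bulky ortho-silyloxyaryl group. O- versus C-attack, linear versus branched prenyl transfer and the enantiomeric excess are all uncertain, and any minor enantiomer of 17 becomes a hard-to-remove C3 epimer after step 10. The fallback sets out from 15 and comes back at 17. The enol oxygen of 15 is acylated with prenyl 1H-imidazole-1-carboxylate (made from prenol and carbonyldiimidazole) to give the enol prenyl carbonate F1. F1 is then treated with Pd2(dba)3 and the appropriate enantiomer of tert-butyl-PHOX in toluene at rt. This decarboxylative asymmetric allylic alkylation generates the enolate and the π-prenyl cation as a contact ion pair with no external base, and collapse at carbon returns 17.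

**Risk at step 10 (Diels–Alder).** The diene is flanked by two silyloxy groups, the exo:endo ratio of such borate-catalysed cycloadditions is often near 1:1, and only the exo isomer is usable. The fallback sets out from 17 and comes back at 23, bypassing 20 and 21. Diene 17 is heated (or treated with Me2AlCl) with the ynone F2, prepared by acyl Sonogashira coupling of the corresponding aroyl chloride and arylacetylene. This gives the cyclohexa-1,4-diene F3, whose two C1' epimers (diastereomers because C3 is fixed) are separated. Conjugate reduction of F3 with [(Ph3P)CuH]6 delivers hydride to C5' anti to the C1' aryl group. The resulting enolate is protonated at −78 °C anti to both aryl groups, which sets C5' and C6' together and gives 23.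

**Risk at step 12 (kinetic protonation).** Enolisation of the hindered ketone may be incomplete, and proton return from HN(SiMe3)2 or equilibration by excess base would give back the all-trans ketone. The fallback sets out from 21 and comes back at 24, bypassing 23. The potassium enolate is trapped with Me3SiCl and the trimethylsilyl enol ether F4 is isolated free of amine and base. HF·pyridine at −20 °C → rt then cleaves the enol ether, with ketonisation by proton delivery anti to the two flanking aryl groups, and removes all aryl silyl ethers in the same operation to give 24.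

## Further compounds

F1 | step 8 | 3-[2,4-bis(TBSO)phenyl]-5,7-bis(TBSO)-6-[(1E)-3-methylbuta-1,3-dien-1-yl]-2-oxo-2H-chromen-4-yl 3-methylbut-2-en-1-yl carbonate | O=C1Oc2cc(O[Si](C)(C)C(C)(C)C)c(/C=C/C(C)=C)c(O[Si](C)(C)C(C)(C)C)c2C(OC(=O)OCC=C(C)C)=C1c1ccc(O[Si](C)(C)C(C)(C)C)cc1O[Si](C)(C)C(C)(C)C
F2 | step 10 | 3-[2,4-bis(TBSO)phenyl]-1-[4-(TBSO)-2-(TIPSO)phenyl]prop-2-yn-1-one | O=C(C#Cc1ccc(O[Si](C)(C)C(C)(C)C)cc1O[Si](C)(C)C(C)(C)C)c1ccc(O[Si](C)(C)C(C)(C)C)cc1O[Si](C(C)C)(C(C)C)C(C)C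
F3 | step 10 | (3S)-3-[2,4-bis(TBSO)phenyl]-6-[(1R)-5-[2,4-bis(TBSO)phenyl]-6-[4-(TBSO)-2-(TIPSO)benzoyl]-3-methylcyclohexa-2,5-dien-1-yl]-5,7-bis(TBSO)-3-(3-methylbut-2-en-1-yl)chromane-2,4-dione (C1' hydrogen oriented as in 24; the descriptor is R only because the ring priorities change) | CC(C)=CC[C@@]1(c2ccc(O[Si](C)(C)C(C)(C)C)cc2O[Si](C)(C)C(C)(C)C)C(=O)Oc2cc(O[Si](C)(C)C(C)(C)C)c([C@H]3C=C(C)CC(c4ccc(O[Si](C)(C)C(C)(C)C)cc4O[Si](C)(C)C(C)(C)C)=C3C(=O)c3ccc(O[Si](C)(C)C(C)(C)C)cc3O[Si](C(C)C)(C(C)C)C(C)C)c(O[Si](C)(C)C(C)(C)C)c2C1=O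
F4 | step 12 | trimethylsilyl enol ether of 21 (C6'=C(OSiMe3)aryl of undefined geometry; C3, C1' and C5' as in 21) | CC(C)=CC[C@@]1(c2ccc(O[Si](C)(C)C(C)(C)C)cc2O[Si](C)(C)C(C)(C)C)C(=O)Oc2cc(O[Si](C)(C)C(C)(C)C)c([C@H]3C=C(C)C[C@@H](c4ccc(O[Si](C)(C)C(C)(C)C)cc4O[Si](C)(C)C(C)(C)C)C3=C(O[Si](C)(C)C)c3ccc(O[Si](C)(C)C(C)(C)C)cc3O[Si](C(C)C)(C(C)C)C(C)C)c(O[Si](C)(C)C(C)(C)C)c2C1=O
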